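**Retrosynthetic overview**

- The free acid is unveiled last from an N-acyl 4-benzyloxazolidinone with LiOOH. The imide is both the stereocontroller and the group that keeps the C1 carboxyl distinct from the methyl ester.
- Key disconnection: the bond between C2 (the α-carbon of the acid) and C1' of the 3-(furan-3-yl)propyl chain, made by decarboxylative radical alkylation of a chelated titanium enolate with the unsymmetrical peroxide 3-chlorobenzoyl 4-(furan-3-yl)butanoyl peroxide. Enabling feature: C2 is an enolizable CH next to the carboxyl carbon, and C1' is a primary CH2 three carbons from furan C3, so its radical (from the butanoic acid by loss of CO2) can reach the furan ring only by a disfavoured 5-endo attack.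
- The (5Z)-enoate is cut by Still–Gennari olefination into a 5-oxopentanoyl imide (from hex-5-enoic acid by ozonolysis) and a homoprenylated bis(trifluoroethyl) phosphonoacetate.
- The furan fragment comes from 3-bromofuran by Negishi coupling with (4-ethoxy-4-oxobutyl)zinc bromide, saponification and carbodiimide coupling with 3-chloroperoxybenzoic acid. No ring is constructed: furan and oxazolidinone are bought as rings, and the oxazolidinone is removed in the last step.

Key step: step 8

Remark: the facial selectivity of the titanium enolate radical alkylation is assumed to follow the chelated Z-enolate model of oxazolidinone imide alkylations (attack anti to the C4 benzyl group); the auxiliary is used as the enantiomer that delivers the drawn configuration at C2.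

**Route**

Step 1
Reactants: 1 3-bromofuran; 2 (4-ethoxy-4-oxobutyl)zinc bromide
Product: 3 ethyl 4-(furan-3-yl)butanoate
Conditions: Pd(OAc)2 (2 mol %), SPhos (4 mol %), THF, rt → 45 °C
Reagents that add atoms: none
Why: Negishi coupling, in which zerovalent palladium ligated by SPhos should insert into the C3–Br bond of the furan, the ester-tolerant primary alkylzinc transmetalates, and reductive elimination outruns β-hydride elimination.

Step 2
Reactants: 3 ethyl 4-(furan-3-yl)butanoate
Product: 5 4-(furan-3-yl)butanoic acid, via lithium 4-(furan-3-yl)butanoate 4 (not isolated)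
Conditions: LiOH·H2O, THF/MeOH/H2O, rt; then 1 M HCl, 0 °C, to pH 3
Reagents that add atoms: lithium hydroxide, [Li+].[OH-]
Why: Saponification (acyl-oxygen cleavage by hydroxide) of an unhindered ethyl ester, with the furan stable to base and to brief cold acidification.

Step 3
Reactants: 5 4-(furan-3-yl)butanoic acid
Product: 6 3-chlorobenzoyl 4-(furan-3-yl)butanoyl peroxide
Conditions: DCC, CH2Cl2, −20 °C; purified mCPBA (0.95 equiv) added slowly in CH2Cl2, −20 → 0 °C; filtered cold and used as a solution
Reagents that add atoms: 3-chloroperoxybenzoic acid (mCPBA), OOC(=O)c1cccc(Cl)c1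
Why: Carbodiimide coupling of a carboxylic acid with a peroxy acid, the classical route to unsymmetrical diacyl peroxides, with the peracid added slowly and cold to the carbodiimide-activated acid so that it should be acylated as it arrives and not accumulate to oxidize the furan.

Step 4
Reactants: 7 hex-5-enoic acid; 8 4-benzyl-1,3-oxazolidin-2-one (of the handedness required in step 8)
Product: 10 4-benzyl-3-(hex-5-enoyl)-1,3-oxazolidin-2-one, via mixed pivalic anhydride 9 (not isolated)
Conditions: t-BuCOCl, Et3N, THF, −20 °C; then 8, LiCl, −20 °C → rt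
Reagents that add atoms: none
Why: N-acylation of the oxazolidinone through a mixed anhydride, in which the hindered pivaloyl carbonyl directs attack to the hexenoyl carbonyl and the existing stereocentre is untouched.

Step 5
Reactants: 10 4-benzyl-3-(hex-5-enoyl)-1,3-oxazolidin-2-one
Product: 12 5-(4-benzyl-2-oxo-1,3-oxazolidin-3-yl)-5-oxopentanal, via secondary ozonide 11 (not isolated)
Conditions: O3, CH2Cl2, −78 °C; then PPh3, −78 °C → rt
Reagents that add atoms: ozone, [O-][O+]=O
Why: Ozonolysis with reductive work-up, the terminal alkene being the only ozone-reactive site at −78 °C (imide and phenyl ring are inert) and no furan being present yet.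

Step 6
Reactants: 13 methyl 2-[bis(2,2,2-trifluoroethoxy)phosphoryl]acetate; 14 5-bromo-2-methylpent-2-ene
Product: 16 methyl 2-[bis(2,2,2-trifluoroethoxy)phosphoryl]-6-methylhept-5-enoate (racemic), via sodium phosphonoacetate anion 15 (not isolated)
Conditions: NaH, DMF, 0 °C; then 14 (limiting), n-Bu4NI (cat.), 0 → 50 °C
Reagents that add atoms: none
Why: SN2 C-alkylation of the stabilized phosphonoacetate anion by a primary homoallylic bromide under iodide catalysis, with excess 13 to suppress dialkylation.

Step 7
Reactants: 12 5-(4-benzyl-2-oxo-1,3-oxazolidin-3-yl)-5-oxopentanal; 16 methyl 2-[bis(2,2,2-trifluoroethoxy)phosphoryl]-6-methylhept-5-enoate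
Product: 18 methyl (2Z)-7-(4-benzyl-2-oxo-1,3-oxazolidin-3-yl)-2-(4-methylpent-3-en-1-yl)-7-oxohept-2-enoate, via potassium phosphonate anion 17 (not isolated)
Conditions: KN(SiMe3)2, 18-crown-6, THF, −78 °C; then 12, −78 °C
Reagents that add atoms: none
Why: Still–Gennari olefination, in which the electron-poor bis(trifluoroethyl) phosphonate under dissociating conditions eliminates from the kinetic adduct and should give the Z-trisubstituted enoate (ester cis to the new chain), while the non-basic anion leaves aldehyde and imide un-enolized.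

Step 8
Reactants: 18 methyl (2Z)-7-(4-benzyl-2-oxo-1,3-oxazolidin-3-yl)-2-(4-methylpent-3-en-1-yl)-7-oxohept-2-enoate; 6 3-chlorobenzoyl 4-(furan-3-yl)butanoyl peroxide
Product: 20 methyl (2Z,6R)-6-[(4-benzyl-2-oxo-1,3-oxazolidin-3-yl)carbonyl]-9-(furan-3-yl)-2-(4-methylpent-3-en-1-yl)non-2-enoate, via trichlorotitanium Z-enolate 19 (not isolated)
Conditions: TiCl4, i-Pr2NEt, CH2Cl2, 0 °C; then 6, 0 °C → rt
Reagents that add atoms: none
Why: Soft enolization converts only the bidentate imide of 18 into the chelated Z-enolate 19, whose tetravalent titanium enolate / trivalent titanium α-acyl radical character allows inner-sphere single-electron transfer to the O–O bond of 6; the peroxide radical anion should break into titanium-bound 3-chlorobenzoate (the better-stabilized carboxylate) and the aliphatic acyloxyl radical, which loses CO2 far faster than an aroyloxyl radical would, and the primary 3-(furan-3-yl)propyl radical recombines with the titanium-bound α-radical to form the C2–C1' bond. The closest known reaction type is the stereoselective decarboxylative alkylation of titanium enolates of chiral N-acyl oxazolidinones with diacyl peroxides of primary aliphatic acids, which delivers the unactivated primary alkyl group that enolate alkylation with a halide installs poorly; the unsymmetrical peroxide is chosen so that only one furan-bearing acyl group is spent. No ring is closed. The new stereocentre is controlled by the benzyl group at C4 of the oxazolidinone, which shields one face of the chelated Z-enolate so that the radical bonds anti to it, with the auxiliary enantiomer chosen to give R at C2 (the enoate-bearing chain outranks the furylpropyl chain). The step needs chemoselective enolization (secured by chelation and the higher acidity of the imide over the methyl enoate), C–C rather than C–O bonding (secured by fast decarboxylation of the aliphatic acyloxyl radical and by departure of the aroyl half as carboxylate), and inertness of the other π systems (the nucleophilic primary radical is mismatched with the electron-rich furan and trisubstituted alkene, attack on the furan would be 5-endo, and the α,β-disubstituted enoate is a slow radical acceptor).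

Step 9
Reactants: 20 methyl (2Z,6R)-6-[(4-benzyl-2-oxo-1,3-oxazolidin-3-yl)carbonyl]-9-(furan-3-yl)-2-(4-methylpent-3-en-1-yl)non-2-enoate
Product: 23 (2R,5Z)-2-[3-(furan-3-yl)propyl]-6-(methoxycarbonyl)-10-methylundeca-5,9-dienoic acid, via lithium peroxycarboxylate 21 (not isolated), via lithium carboxylate 22 (not isolated)
Conditions: LiOH, 30% aq. H2O2, THF/H2O (3:1), 0 °C; then aq. Na2SO3; then 1 M HCl, 0 °C, to pH 3
Reagents that add atoms: hydrogen peroxide (as lithium hydroperoxide), OO
Why: Hydroperoxide cleavage of the N-acyl oxazolidinone, in which the α-effect nucleophile should attack the exocyclic imide carbonyl far faster than hydroxide attacks the hindered conjugated methyl ester at 0 °C, under conditions that do not epimerize C2 and that return the auxiliary.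

**Compound list**

1 | 3-bromofuran | Brc1ccoc1 | starting material
2 | (4-ethoxy-4-oxobutyl)zinc bromide (solution in THF) | CCOC(=O)CCC[Zn]Br | starting material
3 | ethyl 4-(furan-3-yl)butanoate | CCOC(=O)CCCc1ccoc1 | intermediate
4 | lithium 4-(furan-3-yl)butanoate | [Li+].[O-]C(=O)CCCc1ccoc1 | intermediate
5 | 4-(furan-3-yl)butanoic acid | OC(=O)CCCc1ccoc1 | intermediate
6 | 3-chlorobenzoyl 4-(furan-3-yl)butanoyl peroxide | O=C(CCCc1ccoc1)OOC(=O)c1cccc(Cl)c1 | intermediate
7 | hex-5-enoic acid | C=CCCCC(=O)O | starting material
8 | 4-benzyl-1,3-oxazolidin-2-one (one enantiomer; the structures in this list do not show the hand of the auxiliary) | O=C1NC(Cc2ccccc2)CO1 | starting material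
9 | hex-5-enoic 2,2-dimethylpropanoic anhydride | C=CCCCC(=O)OC(=O)C(C)(C)C | intermediate
10 | 4-benzyl-3-(hex-5-enoyl)-1,3-oxazolidin-2-one | C=CCCCC(=O)N1C(Cc2ccccc2)COC1=O | intermediate
11 | 4-benzyl-3-[4-(1,2,4-trioxolan-3-yl)butanoyl]-1,3-oxazolidin-2-one (ozonide, diastereomer mixture) | O=C(CCCC1OCOO1)N1C(Cc2ccccc2)COC1=O | intermediate
12 | 5-(4-benzyl-2-oxo-1,3-oxazolidin-3-yl)-5-oxopentanal | O=CCCCC(=O)N1C(Cc2ccccc2)COC1=O | intermediate
13 | methyl 2-[bis(2,2,2-trifluoroethoxy)phosphoryl]acetate | COC(=O)CP(=O)(OCC(F)(F)F)OCC(F)(F)F | starting material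
14 | 5-bromo-2-methylpent-2-ene | CC(C)=CCCBr | starting material
15 | sodium salt of 13 (phosphonoacetate anion) | [Na+].COC(=O)[CH-]P(=O)(OCC(F)(F)F)OCC(F)(F)F | intermediate
16 | methyl 2-[bis(2,2,2-trifluoroethoxy)phosphoryl]-6-methylhept-5-enoate (racemic) | COC(=O)C(CCC=C(C)C)P(=O)(OCC(F)(F)F)OCC(F)(F)F | intermediate
17 | potassium salt of 16 (phosphonate anion) | [K+].COC(=O)[C-](CCC=C(C)C)P(=O)(OCC(F)(F)F)OCC(F)(F)F | intermediate
18 | methyl (2Z)-7-(4-benzyl-2-oxo-1,3-oxazolidin-3-yl)-2-(4-methylpent-3-en-1-yl)-7-oxohept-2-enoate | COC(=O)/C(=C\CCCC(=O)N1C(Cc2ccccc2)COC1=O)CCC=C(C)C | intermediate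
19 | trichlorotitanium Z-enolate of 18 | COC(=O)/C(=C\CC/C=C(\O[Ti](Cl)(Cl)Cl)N1C(Cc2ccccc2)COC1=O)CCC=C(C)C | intermediate
20 | methyl (2Z,6R)-6-[(4-benzyl-2-oxo-1,3-oxazolidin-3-yl)carbonyl]-9-(furan-3-yl)-2-(4-methylpent-3-en-1-yl)non-2-enoate | COC(=O)/C(=C\CC[C@@H](CCCc1ccoc1)C(=O)N1C(Cc2ccccc2)COC1=O)CCC=C(C)C | intermediate
21 | lithium (2R,5Z)-2-[3-(furan-3-yl)propyl]-6-(methoxycarbonyl)-10-methylundeca-5,9-dieneperoxoate | [Li+].COC(=O)/C(=C\CC[C@@H](CCCc1ccoc1)C(=O)O[O-])CCC=C(C)C | intermediate
22 | lithium (2R,5Z)-2-[3-(furan-3-yl)propyl]-6-(methoxycarbonyl)-10-methylundeca-5,9-dienoate | [Li+].COC(=O)/C(=C\CC[C@@H](CCCc1ccoc1)C(=O)[O-])CCC=C(C)C | intermediate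
23 | (2R,5Z)-2-[3-(furan-3-yl)propyl]-6-(methoxycarbonyl)-10-methylundeca-5,9-dienoic acid | COC(=O)/C(=C\CC[C@@H](CCCc1ccoc1)C(=O)O)CCC=C(C)C | target

**Step count and risks**

Total step count: 9. Longest linear sequence: 5 steps (steps 4, 5, 7, 8, 9; the branch through steps 1, 2, 3, 8, 9 is equally long).

Steps most likely to fail:

1. Step 8. The enolate may be intercepted at a peroxide oxygen (α-acyloxylation), the unsymmetrical peroxide may fragment toward the aroyloxyl radical, the primary radical may decay before C–C coupling, or the Lewis acid may degrade the furan during the reaction. The fallback sets out from imide F8, made from commercial (R)-4-benzyl-1,3-oxazolidin-2-one as in steps 4, 5 and 7, and comes back at step 9 with imide F9, building the same bond by two-electron enolate chemistry and attaching the furan afterwards. F8 is deprotonated with NaN(SiMe3)2 (THF, −78 °C) to its sodium Z-enolate F1 (not isolated), which is alkylated by allyl iodide anti to the benzyl group to give methyl (2Z,6S)-6-{[(4R)-4-benzyl-2-oxo-1,3-oxazolidin-3-yl]carbonyl}-2-(4-methylpent-3-en-1-yl)nona-2,8-dienoate F2. F2 has the same spatial arrangement as F9; the descriptor changes only because allyl outranks the enoate chain. The terminal alkene alone is then hydroborated with 9-borabicyclo[3.3.1]nonane (THF, 0 °C → rt) to the B-alkyl borane F3 (not isolated). B-alkyl Suzuki–Miyaura coupling of F3 with 3-bromofuran 1 (PdCl2(dppf), aq. K3PO4, DMF/THF, rt) should give F9.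

2. Step 3. Oxidation of the furan ring by the neutral peracid may compete with its acylation, and the carbodiimide-activated acid may rearrange to the N-acylurea before the peracid reaches it. The fallback sets out from 5 and comes back at 6, activating the acid as its chloride and acylating the peroxycarboxylate anion, which is a nucleophile and not an electrophilic oxidant. 5 is converted with 1-chloro-N,N,2-trimethylprop-1-en-1-amine (CH2Cl2, 0 °C, neutral conditions) into 4-(furan-3-yl)butanoyl chloride F4 (not isolated). This solution is added at 0 °C to sodium 3-chloroperoxybenzoate, preformed from mCPBA and aq. NaOH (1 equiv), in CH2Cl2/H2O with n-Bu4NHSO4 (cat.), which should give 6.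

3. Step 6. Alkylation of the weakly nucleophilic fluorinated phosphonate anion may be sluggish or go twice, elimination of the homoallylic bromide may compete, and the trifluoroethyl esters may be lost at the temperature needed. The fallback sets out from 14 and comes back at 16, forming the C–C bond on a more nucleophilic phosphonate and exchanging the phosphorus esters afterwards. Commercial trimethyl phosphonoacetate is alkylated with 14 (NaH, DMF, 60 °C) to methyl 2-(dimethoxyphosphoryl)-6-methylhept-5-enoate F5. Selective P-demethylation with Me3SiBr (CH2Cl2, 0 °C → rt) gives the bis(trimethylsilyl) phosphonate F6 (not isolated). Oxalyl chloride with catalytic DMF converts F6 into the phosphonic dichloride F7 (not isolated), which with CF3CH2OH and pyridine (CH2Cl2, 0 °C) should give 16.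

**Further compounds**

F1 | step 8 | sodium Z-enolate of F8 | [Na+].COC(=O)/C(=C\CC/C=C(\[O-])N1[C@H](Cc2ccccc2)COC1=O)CCC=C(C)C
F2 | step 8 | methyl (2Z,6S)-6-{[(4R)-4-benzyl-2-oxo-1,3-oxazolidin-3-yl]carbonyl}-2-(4-methylpent-3-en-1-yl)nona-2,8-dienoate | COC(=O)/C(=C\CC[C@@H](CC=C)C(=O)N1[C@H](Cc2ccccc2)COC1=O)CCC=C(C)C
F3 | step 8 | methyl (2Z,6R)-6-{[(4R)-4-benzyl-2-oxo-1,3-oxazolidin-3-yl]carbonyl}-9-(9-borabicyclo[3.3.1]nonan-9-yl)-2-(4-methylpent-3-en-1-yl)non-2-enoate | COC(=O)/C(=C\CC[C@@H](CCCB1C2CCCC1CCC2)C(=O)N1[C@H](Cc2ccccc2)COC1=O)CCC=C(C)C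
F4 | step 3 | 4-(furan-3-yl)butanoyl chloride | O=C(Cl)CCCc1ccoc1
F5 | step 6 | methyl 2-(dimethoxyphosphoryl)-6-methylhept-5-enoate | COC(=O)C(CCC=C(C)C)P(=O)(OC)OC
F6 | step 6 | methyl 2-{bis[(trimethylsilyl)oxy]phosphoryl}-6-methylhept-5-enoate | COC(=O)C(CCC=C(C)C)P(=O)(O[Si](C)(C)C)O[Si](C)(C)C
F7 | step 6 | methyl 2-(dichlorophosphoryl)-6-methylhept-5-enoate | COC(=O)C(CCC=C(C)C)P(=O)(Cl)Cl
F8 | step 8 | methyl (2Z)-7-[(4R)-4-benzyl-2-oxo-1,3-oxazolidin-3-yl]-2-(4-methylpent-3-en-1-yl)-7-oxohept-2-enoate | COC(=O)/C(=C\CCCC(=O)N1[C@H](Cc2ccccc2)COC1=O)CCC=C(C)C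
F9 | step 8 | methyl (2Z,6R)-6-{[(4R)-4-benzyl-2-oxo-1,3-oxazolidin-3-yl]carbonyl}-9-(furan-3-yl)-2-(4-methylpent-3-en-1-yl)non-2-enoate | COC(=O)/C(=C\CC[C@@H](CCCc1ccoc1)C(=O)N1[C@H](Cc2ccccc2)COC1=O)CCC=C(C)C
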